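**Retrosynthetic overview**

- Feature: in the imidazole ring, C5 bears only hydrogen and lies between N1 and C4, which carries the 6-bromoindol-3-yl group; C2 carries the indol-3-yl group. N1–C5 therefore maps onto the N–CH2 of glycine, C2 onto the carbonyl carbon of an indole-3-carboxamide, and C4–N3 onto the C=N of an aldimine of 6-bromoindole-3-carboxaldehyde.
- Key disconnection: imidazole bonds C4–C5 and C2–N3 are cut to give the münchnone of N-(2,4-dimethoxybenzyl)-N-(1-tosylindole-3-carbonyl)glycine 10 and N-tosyl aldimine 14. The forward step is a [3+2] addition followed by loss of CO2 and toluenesulfinic acid.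
- Acid 10 comes from glycine benzyl ester by reductive alkylation, N-acylation with the chloride of 1-tosylindole-3-carboxylic acid and hydrogenolysis. Imine 14 comes from 6-bromoindole-3-carboxaldehyde by N-tosylation and condensation with TsNH2.
- Ring order: both indoles are bought; the imidazole is the only ring made (step 8). The N-benzyl group is then removed by acid and the two sulfonyl groups by base.

Key step: step 8

Assumption: the two N–H tautomers of the 2,4-disubstituted imidazole interconvert freely, so the nitrogen that carried the benzyl group need not be specified after its removal. Indole-3-carboxaldehyde replaces indole-3-carboxylic acid as starting material because N-tosylation of the aldehyde and chlorite oxidation is cleaner than sulfonylation of the acid dianion.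

**Route**

Step 1
Reactants: 1 indole-3-carboxaldehyde
Product: 2 1-tosylindole-3-carboxaldehyde
Conditions: TsCl, Et3N, DMAP (cat.), CH2Cl2, 0 °C to rt
Reagents that add atoms: p-toluenesulfonyl chloride, Cc1ccc(cc1)S(=O)(=O)Cl
Why: The formyl group acidifies the indole N–H enough for amine/DMAP-mediated N-sulfonylation, a standard indole N-protection that also lowers the nucleophilicity of the ring for the later acid steps.

Step 2
Reactants: 2 1-tosylindole-3-carboxaldehyde
Product: 3 1-tosylindole-3-carboxylic acid
Conditions: NaClO2, NaH2PO4, 2-methyl-2-butene, t-BuOH/THF/H2O, rt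
Reagents that add atoms: sodium chlorite, [Na+].[O-]Cl=O
Why: Pinnick oxidation converts the aryl aldehyde to the acid under buffered conditions that leave the N-sulfonyl group intact, with 2-methyl-2-butene scavenging HOCl so that the indole is not chlorinated.

Step 3
Reactants: 4 glycine benzyl ester hydrochloride; 5 2,4-dimethoxybenzaldehyde
Product: 7 benzyl N-(2,4-dimethoxybenzyl)glycinate, via benzyl N-(2,4-dimethoxybenzylidene)glycinate 6 (not isolated)
Conditions: Et3N, NaBH(OAc)3, 1,2-dichloroethane, rt
Reagents that add atoms: none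
Why: Reductive amination with NaBH(OAc)3 reduces the imine 6 formed in situ faster than the aldehyde and does not touch the benzyl ester, and a slight excess of the amine limits double alkylation.

Step 4
Reactants: 3 1-tosylindole-3-carboxylic acid; 7 benzyl N-(2,4-dimethoxybenzyl)glycinate
Product: 9 benzyl N-(2,4-dimethoxybenzyl)-N-(1-tosylindole-3-carbonyl)glycinate, via 1-tosylindole-3-carbonyl chloride 8 (not isolated)
Conditions: (COCl)2, DMF (cat.), CH2Cl2, 0 °C to rt; evaporate; then 7, Et3N, DMAP (cat.), CH2Cl2, 0 °C to rt
Reagents that add atoms: none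
Why: Acid chloride formation followed by acylation of the secondary amine is the dependable way to a hindered tertiary amide, and the benzyl ester lets the carboxyl be freed later without base, which would strip the labile sulfonyl group of a 3-acyl-N-tosylindole.

Step 5
Reactants: 9 benzyl N-(2,4-dimethoxybenzyl)-N-(1-tosylindole-3-carbonyl)glycinate
Product: 10 N-(2,4-dimethoxybenzyl)-N-(1-tosylindole-3-carbonyl)glycine
Conditions: H2 (1 atm), 10% Pd/C, EtOAc/MeOH, rt
Reagents that add atoms: none
Why: Catalytic hydrogenolysis cleaves the O-benzyl ester selectively, since the N-dimethoxybenzyl amide, the sulfonamide and the indole ring are inert to hydrogen over Pd/C at 1 atm and this half carries no bromine.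

Step 6
Reactants: 11 6-bromoindole-3-carboxaldehyde
Product: 12 6-bromo-1-tosylindole-3-carboxaldehyde
Conditions: TsCl, Et3N, DMAP (cat.), CH2Cl2, 0 °C to rt
Reagents that add atoms: p-toluenesulfonyl chloride, Cc1ccc(cc1)S(=O)(=O)Cl
Why: This is the same N-sulfonylation as in step 1, and the tosyl group removes the vinylogous-amide character of the formyl group so that it becomes a better electrophile for imine formation and for the cycloaddition.

Step 7
Reactants: 12 6-bromo-1-tosylindole-3-carboxaldehyde; 13 p-toluenesulfonamide
Product: 14 (E)-N-[(6-bromo-1-tosylindol-3-yl)methylidene]-4-methylbenzenesulfonamide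
Conditions: TiCl4, Et3N, CH2Cl2, 0 °C to rt
Reagents that add atoms: none
Why: Condensation of an aryl aldehyde with a sulfonamide mediated by TiCl4 and Et3N, in which the titanium reagent is both Lewis acid and irreversible water scavenger, should give the thermodynamically preferred (E)-N-sulfonyl aldimine.

Step 8
Reactants: 10 N-(2,4-dimethoxybenzyl)-N-(1-tosylindole-3-carbonyl)glycine; 14 (E)-N-[(6-bromo-1-tosylindol-3-yl)methylidene]-4-methylbenzenesulfonamide
Product: 18 1-(2,4-dimethoxybenzyl)-4-(6-bromo-1-tosylindol-3-yl)-2-(1-tosylindol-3-yl)imidazole, via münchnone 15 (not isolated), via bicyclic lactone cycloadduct 16 (not isolated), via cyclic azomethine ylide 17 (not isolated)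
Conditions: N,N'-diisopropylcarbodiimide (DIC, slow addition), 14 (1.5 equiv), 4 Å molecular sieves, CH2Cl2, rt to 40 °C
Reagents that add atoms: none
Why: DIC dehydrates acid 10 to münchnone 15 (the amide oxygen closes the oxazolium ring by 5-exo-trig attack on the carbodiimide-activated carboxyl), a mesoionic azomethine ylide across C2–N3–C4 of the oxazolium ring that is trapped as it forms. Its unsubstituted, enolate-like C4 (the glycine carbon) bonds to the electrophilic carbon of sulfonylimine 14 and the sulfonamide nitrogen bonds to the iminium-like C2, an intermolecular [3+2] annulation (concerted, or Mannich addition then closure) that builds the five-membered N–C–N–C–C ring inside bicyclic lactone 16. Retro-[3+2] loss of CO2 from 16 leaves ylide 17, and expulsion of toluenesulfinate followed by loss of the proton on the carbon bearing the bromoindolyl group aromatises it to imidazole 18, in which C4–C5 and C2–N3 (imidazole numbering) are the two new skeletal bonds. The closest known reaction type is the imidazole synthesis from carbodiimide-generated münchnones and N-sulfonyl aldimines, applied here to two N-tosylindol-3-yl partners. No stereocenter survives in 18, so the exo/endo make-up of 16 is immaterial. The selectivity needed is regiochemical (2,4-diaryl, not 4,5-diaryl); it is secured by the polarity match of the most nucleophilic and least hindered dipole terminus (the glycine CH) with the imine carbon, and slow addition of DIC to a solution already holding excess 14 keeps the münchnone concentration low so that cycloaddition outruns its self-acylation.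

Step 9
Reactants: 18 1-(2,4-dimethoxybenzyl)-4-(6-bromo-1-tosylindol-3-yl)-2-(1-tosylindol-3-yl)imidazole
Product: 19 4-(6-bromo-1-tosylindol-3-yl)-2-(1-tosylindol-3-yl)-1H-imidazole
Conditions: CF3CO2H, anisole, 70 °C
Reagents that add atoms: none
Why: This is an SN1 acidolysis in which the protonated imidazole leaves from the N–CH2 bond to give the 2,4-dimethoxybenzyl cation, which anisole captures by Friedel–Crafts alkylation, while the N-tosylindoles are acid-stable and too deactivated to be re-alkylated (a silane scavenger is avoided because silane in CF3CO2H can reduce indoles).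

Step 10
Reactants: 19 4-(6-bromo-1-tosylindol-3-yl)-2-(1-tosylindol-3-yl)-1H-imidazole
Product: 20 nortopsentin C
Conditions: KOH, MeOH/THF/H2O, 65 °C
Reagents that add atoms: none
Why: Hydroxide attacks the sulfur of each N-sulfonylindole and expels the stabilised indolide (nucleophilic desulfonylation of N-tosylindoles), under conditions that leave the aryl bromide and the imidazole untouched.

**Compound list**

1 | indole-3-carboxaldehyde | O=Cc1c[nH]c2ccccc12 | starting material
2 | 1-tosylindole-3-carboxaldehyde | Cc1ccc(cc1)S(=O)(=O)n1cc(C=O)c2ccccc12 | intermediate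
3 | 1-tosylindole-3-carboxylic acid | Cc1ccc(cc1)S(=O)(=O)n1cc(C(=O)O)c2ccccc12 | intermediate
4 | glycine benzyl ester hydrochloride | Cl.NCC(=O)OCc1ccccc1 | starting material
5 | 2,4-dimethoxybenzaldehyde | COc1ccc(C=O)c(OC)c1 | starting material
6 | benzyl (E)-N-(2,4-dimethoxybenzylidene)glycinate (not isolated) | COc1ccc(/C=N/CC(=O)OCc2ccccc2)c(OC)c1 | intermediate
7 | benzyl N-(2,4-dimethoxybenzyl)glycinate | COc1ccc(CNCC(=O)OCc2ccccc2)c(OC)c1 | intermediate
8 | 1-tosylindole-3-carbonyl chloride (not isolated) | Cc1ccc(cc1)S(=O)(=O)n1cc(C(=O)Cl)c2ccccc12 | intermediate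
9 | benzyl N-(2,4-dimethoxybenzyl)-N-(1-tosylindole-3-carbonyl)glycinate | COc1ccc(CN(CC(=O)OCc2ccccc2)C(=O)c2cn(S(=O)(=O)c3ccc(C)cc3)c3ccccc23)c(OC)c1 | intermediate
10 | N-(2,4-dimethoxybenzyl)-N-(1-tosylindole-3-carbonyl)glycine | COc1ccc(CN(CC(=O)O)C(=O)c2cn(S(=O)(=O)c3ccc(C)cc3)c3ccccc23)c(OC)c1 | intermediate
11 | 6-bromoindole-3-carboxaldehyde | O=Cc1c[nH]c2cc(Br)ccc12 | starting material
12 | 6-bromo-1-tosylindole-3-carboxaldehyde | Cc1ccc(cc1)S(=O)(=O)n1cc(C=O)c2ccc(Br)cc12 | intermediate
13 | p-toluenesulfonamide | Cc1ccc(cc1)S(N)(=O)=O | starting material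
14 | (E)-N-[(6-bromo-1-tosylindol-3-yl)methylidene]-4-methylbenzenesulfonamide | Cc1ccc(cc1)S(=O)(=O)/N=C/c1cn(S(=O)(=O)c2ccc(C)cc2)c2cc(Br)ccc12 | intermediate
15 | 3-(2,4-dimethoxybenzyl)-2-(1-tosylindol-3-yl)-1,3-oxazol-3-ium-5-olate, the münchnone (not isolated) | COc1ccc(C[n+]2cc([O-])oc2-c2cn(S(=O)(=O)c3ccc(C)cc3)c3ccccc23)c(OC)c1 | intermediate
16 | 5-(6-bromo-1-tosylindol-3-yl)-7-(2,4-dimethoxybenzyl)-6-tosyl-1-(1-tosylindol-3-yl)-2-oxa-6,7-diazabicyclo[2.2.1]heptan-3-one, transient cycloadduct of undefined relative configuration (not isolated) | O=C1OC2(c3cn(S(=O)(=O)c4ccc(C)cc4)c4ccccc34)N(Cc3ccc(OC)cc3OC)C1C(c1cn(S(=O)(=O)c3ccc(C)cc3)c3cc(Br)ccc13)N2S(=O)(=O)c1ccc(C)cc1 | intermediate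
17 | cyclic azomethine ylide left after CO2 loss: 4-(6-bromo-1-tosylindol-3-yl)-1-(2,4-dimethoxybenzyl)-3-tosyl-2-(1-tosylindol-3-yl)-3,4-dihydroimidazol-1-ium-5-ide (not isolated) | COc1ccc(C[N+]2=C(c3cn(S(=O)(=O)c4ccc(C)cc4)c4ccccc34)N(S(=O)(=O)c3ccc(C)cc3)C(c3cn(S(=O)(=O)c4ccc(C)cc4)c4cc(Br)ccc34)[CH-]2)c(OC)c1 | intermediate
18 | 1-(2,4-dimethoxybenzyl)-4-(6-bromo-1-tosylindol-3-yl)-2-(1-tosylindol-3-yl)imidazole | COc1ccc(Cn2cc(nc2-c2cn(S(=O)(=O)c3ccc(C)cc3)c3ccccc23)-c2cn(S(=O)(=O)c3ccc(C)cc3)c3cc(Br)ccc23)c(OC)c1 | intermediate
19 | 4-(6-bromo-1-tosylindol-3-yl)-2-(1-tosylindol-3-yl)-1H-imidazole | Cc1ccc(cc1)S(=O)(=O)n1cc(-c2nc(c[nH]2)-c2cn(S(=O)(=O)c3ccc(C)cc3)c3cc(Br)ccc23)c2ccccc12 | intermediate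
20 | nortopsentin C | Brc1ccc2c(-c3c[nH]c(-c4c[nH]c5ccccc45)n3)c[nH]c2c1 | target

**Step count**

Total: 10 steps. Longest linear sequence: 7 steps (steps 1, 2, 4, 5, 8, 9, 10).

**Steps most likely to fail**

1. Step 8 (key step).
- What may go wrong: the C4-unsubstituted münchnone may acylate itself or dimerise faster than it is captured by the heteroaryl imine. The activated acid may rearrange to an N-acylurea. The imine may be lost to adventitious water or to addition of the liberated sulfinic acid. The dipole may add with reversed orientation.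
- Fallback (Davidson-type imidazole synthesis from an α-acyloxy ketone and ammonia, no dipole involved): it sets out from aldehyde 12 and acid 3 and comes back at compound 19.
- Aldehyde 12 with MeMgBr (THF, −78 °C) should give racemic 1-(6-bromo-1-tosylindol-3-yl)ethanol F1.
- Oxidation with MnO2 (CH2Cl2, rt) should give 3-acetyl-6-bromo-1-tosylindole F2.
- α-Bromination with CuBr2 (EtOAc/CHCl3, reflux) should give 2-bromo-1-(6-bromo-1-tosylindol-3-yl)ethanone F3.
- O-Alkylation of acid 3 with this bromide (K2CO3, DMF, rt) should give 2-(6-bromo-1-tosylindol-3-yl)-2-oxoethyl 1-tosylindole-3-carboxylate F4.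
- Heating this keto ester with a large excess of NH4OAc in toluene or xylene (110–140 °C) should give imidazole 19 directly. It then enters step 10; steps 3–5, 7 and 9 are not needed. Partial loss of a sulfonyl group to ammonia would be harmless, since both are removed in step 10.

2. Step 9.
- What may go wrong: ionisation of the N–benzyl bond of the protonated imidazole may be incomplete, or the dimethoxybenzyl cation may return onto an imidazole nitrogen or an indole carbon.
- Fallback (oxidative instead of acidolytic cleavage): it sets out from 18 and comes back at 19. (NH4)2Ce(NO3)6 in MeCN/H2O at 0 °C to rt oxidises the electron-rich dimethoxyarene by single-electron transfer. Water captures the benzylic cation and the hemiaminal collapses to 19 and 2,4-dimethoxybenzaldehyde. The sulfonylated indoles are deactivated toward the oxidant. No new compound is made.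

3. Step 7.
- What may go wrong: the reversible condensation may stall with a poorly electrophilic heteroaryl aldehyde, and the moisture-sensitive sulfonylimine may hydrolyse during isolation.
- Fallback (stable α-amido sulfone as imine precursor instead of direct dehydrative condensation): it sets out from 12 and 13 and comes back at 14. Aldehyde 12, sulfonamide 13 and sodium p-toluenesulfinate in HCO2H/H2O at rt should precipitate racemic N-[(6-bromo-1-tosylindol-3-yl)(tosyl)methyl]-4-methylbenzenesulfonamide F5. Stirring this sulfone in CH2Cl2 with saturated aqueous NaHCO3 eliminates sulfinate and should deliver imine 14 in the dried organic layer, ready for step 8.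

**Further compounds**

F1 | step 8 | 1-(6-bromo-1-tosylindol-3-yl)ethanol (racemic) | CC(O)c1cn(S(=O)(=O)c2ccc(C)cc2)c2cc(Br)ccc12
F2 | step 8 | 3-acetyl-6-bromo-1-tosylindole | CC(=O)c1cn(S(=O)(=O)c2ccc(C)cc2)c2cc(Br)ccc12
F3 | step 8 | 2-bromo-1-(6-bromo-1-tosylindol-3-yl)ethanone | BrCC(=O)c1cn(S(=O)(=O)c2ccc(C)cc2)c2cc(Br)ccc12
F4 | step 8 | 2-(6-bromo-1-tosylindol-3-yl)-2-oxoethyl 1-tosylindole-3-carboxylate | Cc1ccc(cc1)S(=O)(=O)n1cc(C(=O)OCC(=O)c2cn(S(=O)(=O)c3ccc(C)cc3)c3cc(Br)ccc23)c2ccccc12
F0 | step 9 | none | none
F5 | step 7 | N-[(6-bromo-1-tosylindol-3-yl)(tosyl)methyl]-4-methylbenzenesulfonamide (racemic) | Cc1ccc(cc1)S(=O)(=O)NC(c1cn(S(=O)(=O)c2ccc(C)cc2)c2cc(Br)ccc12)S(=O)(=O)c1ccc(C)cc1
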